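**Retrosynthetic overview**

1. Numbering (terpenoid): ring A = C1–C5 and C10, ring B = C5–C10; C4 carries the exocyclic CH2, C5 the angular CH3, C8 the CH3, C9 the CH2OH and the arylmethyl group, C10 the ring-fusion H.
2. Late disconnections: the MOM ethers, the aryl CO2Me (carbonylation of an aryl bromide) and the CH2OH (from a tert-butyl ester); the arylmethyl–C9 bond and the C8–H bond are then cut together as a reductive benzylation of a C8=C9 unsaturated ester, which comes from a ring B β-keto ester (C8 ketone → enol triflate → methyl).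
3. Key disconnection: ring B of that β-keto ester is opened at C5–C6 and at C8–C9 in one retro Michael–Dieckmann [3+3] step, giving methyl acrylate (C6–C7–C8) and the monocyclic keto ester tert-butyl (2-methyl-3-oxocyclohexyl)acetate (ring A plus C9 and its ester carbon).
4. Enabling feature: in ring B the quaternary carbons C5 and C9 both flank the ring-fusion CH (C10), and each bears a carbon that can be read as a carbonyl (the C4 methylidene of ring A as a ketone, the CH2OH on C9 as an ester). C5 and C9 are therefore the two α-carbons of a 1,5-keto ester, and C6–C7–C8 is a three-carbon bis-electrophile.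
5. Ring order: ring A is bought (3-ethoxycyclohexenone) and its C10 centre is set by asymmetric conjugate reduction; ring B is closed in the key step with the C5 quaternary centre and the trans ring fusion; the arene (from 2-methoxyresorcinol) is attached afterwards.

Key step: step 3

Remark: names use naphthalene locants (C9 = 1, C8 = 2, C5 = 4a, C4 = 5, C10 = 8a); β is the face of the C5 methyl.
Assumption: the ligand antipode written in step 2 is the one taken to give the (1S) centre; if the sense of induction is opposite, its mirror image is used.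

**Route**

Step 1
Reactants: 1 3-ethoxycyclohex-2-en-1-one; 2 tert-butyl acetate
Product: 4 tert-butyl 2-(3-oxocyclohex-1-en-1-yl)acetate, via tertiary carbinol adduct 3 (not isolated)
Conditions: LiN(i-Pr)2 (1.1 equiv), 2, THF, −78 °C; 1, −78 → 0 °C; 1 M aq. HCl, 0 °C → rt
Reagents that add atoms: water (O)
Why: Stork–Danheiser transposition: 1,2-addition of the lithium enolate of 2 to the vinylogous ester carbonyl gives carbinol 3, and aqueous acid hydrolyses the enol ether and eliminates water to the 3-substituted enone; no stereocentre is formed.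

Step 2
Reactants: 4 tert-butyl 2-(3-oxocyclohex-1-en-1-yl)acetate
Product: 6 tert-butyl 2-[(1S)-2-methyl-3-oxocyclohexyl]acetate, via silyl enol ether 5 (not isolated)
Conditions: Cu(OAc)2·H2O (3 mol%), (R)-DTBM-SEGPHOS (3 mol%), Ph2SiH2 (1.0 equiv), toluene, 0 °C; then MeI (5 equiv), Bu4N[Ph3SiF2] (1.2 equiv), CH2Cl2, 0 °C → rt
Reagents that add atoms: iodomethane (CI)
Why: Ligand-controlled CuH 1,4-reduction of a β-substituted cyclohexenone (asymmetric conjugate reduction) should set the C10 stereocentre (1S) and deliver the regiodefined silyl enol ether 5, whose fluoride-triggered enolate alkylation places the methyl on C5 only; the C5 configuration is irrelevant because C5 is enolised again in step 3.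

Step 3
Reactants: 6 tert-butyl 2-[(1S)-2-methyl-3-oxocyclohexyl]acetate; 7 methyl acrylate
Product: 9 tert-butyl (4aS,8aS)-4a-methyl-2,5-dioxodecahydronaphthalene-1-carboxylate, via keto diester 8 (not isolated)
Conditions: KOt-Bu (0.2 equiv), t-BuOH/THF, 7 (1.1 equiv), 0 °C → rt; then KOt-Bu (2.5 equiv), THF, rt → 40 °C; AcOH
Reagents that add atoms: none
Why: Tandem Michael–Dieckmann annulation, a formal [3+3] union of the keto ester (C5 and C9 nucleophilic) with the acrylate (C6 and C8 electrophilic): the thermodynamic, tetrasubstituted potassium enolate of the ketone adds through C5 to the β-carbon of 7 (C5–C6), then after proton transfer the tert-butyl ester enolate attacks the new methyl ester through C9 (C8–C9), methoxide leaves and deprotonation of the β-keto ester makes the sequence irreversible. The closest known reaction types are the base-mediated Michael addition of 2,3-dialkylcyclohexanones to acrylates and enones (as in Robinson annulations, which alkylate the more substituted α-carbon anti to the 3-substituent) and the one-pot Michael–Dieckmann condensation of ester enolates with acrylates. Ring B is the only ring closed, by a 6-(enolexo)-exo-trig acyl substitution. The only new permanent stereocentre is C5: the acrylate approaches the enolate face anti to the pseudoaxial C10 side chain, so C6 and C9 are trans on ring A and ring B can close only as the trans-decalin with the C5 methyl and the C10 hydrogen anti; C9 stays epimerisable. The step needs C5 rather than C3 alkylation, secured by equilibration to the more substituted enolate, and a single direction of Claisen closure, secured by the tert-butyl ester, which can act as the enolate but not as the acyl acceptor, so the acrylate carbonyl becomes the C8 ketone. Attack of the C3 enolate on the methyl ester would give a bridged diketone that cannot be stabilised as an enolate and should revert under the equilibrating conditions.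

Step 4
Reactants: 9 tert-butyl (4aS,8aS)-4a-methyl-2,5-dioxodecahydronaphthalene-1-carboxylate
Product: 10 tert-butyl (4aS,8aS)-4a-methyl-5-methylidene-2-oxodecahydronaphthalene-1-carboxylate
Conditions: Ph3PCH3Br (4 equiv), KOt-Bu (4 equiv), toluene, 0 → 90 °C; aq. NH4Cl
Reagents that add atoms: methyltriphenylphosphonium bromide (C[P+](c1ccccc1)(c1ccccc1)c1ccccc1.[Br-])
Why: Wittig methylenation: the first equivalent of ylide deprotonates the β-keto ester, whose enolate shields C8 and the ester, so only the hindered C4 ketone is olefinated on heating; no stereocentre is touched.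

Step 5
Reactants: 10 tert-butyl (4aS,8aS)-4a-methyl-5-methylidene-2-oxodecahydronaphthalene-1-carboxylate
Product: 11 tert-butyl (4aS,8aR)-4a-methyl-5-methylidene-2-(trifluoromethylsulfonyloxy)-3,4,4a,5,6,7,8,8a-octahydronaphthalene-1-carboxylate
Conditions: NaH (1.1 equiv), THF, 0 °C; PhNTf2 (1.2 equiv), 0 °C → rt; dilute aq. HCl wash
Reagents that add atoms: N-phenylbis(trifluoromethanesulfonimide) (O=S(=O)(N(c1ccccc1)S(=O)(=O)C(F)(F)F)C(F)(F)F)
Why: O-sulfonylation of the sodium enolate of the β-keto ester (enol triflate formation) is regiospecific for the doubly activated C8/C9 enolate; the C5 and C10 centres are unaffected.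

Step 6
Reactants: 11 tert-butyl (4aS,8aR)-4a-methyl-5-methylidene-2-(trifluoromethylsulfonyloxy)-3,4,4a,5,6,7,8,8a-octahydronaphthalene-1-carboxylate
Product: 12 tert-butyl (4aS,8aR)-2,4a-dimethyl-5-methylidene-3,4,4a,5,6,7,8,8a-octahydronaphthalene-1-carboxylate
Conditions: MeMgBr (1.3 equiv), Fe(acac)3 (5 mol%), THF/NMP, −30 °C
Reagents that add atoms: methylmagnesium bromide (C[Mg]Br)
Why: Iron-catalysed Kumada-type cross-coupling of an enol triflate with MeMgBr replaces OTf by methyl at C8 at low temperature without attack on the tert-butyl ester or the isolated alkene; no stereocentre is formed.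

Step 7
Reactants: 13 2-methoxybenzene-1,3-diol
Product: 14 2,4-dihydroxy-3-methoxybenzaldehyde
Conditions: POCl3 (1.2 equiv), DMF (1.5 equiv), MeCN, 0 °C → rt; H2O, 50 °C
Reagents that add atoms: N,N-dimethylformamide (CN(C)C=O); water (O)
Why: Vilsmeier–Haack formylation: the two equivalent positions ortho to one hydroxyl and para to the other are the only activated sites, and the first formyl group deactivates the ring against a second substitution.

Step 8
Reactants: 14 2,4-dihydroxy-3-methoxybenzaldehyde
Product: 15 5-bromo-2,4-dihydroxy-3-methoxybenzaldehyde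
Conditions: NBS (1.0 equiv), MeCN, 0 °C
Reagents that add atoms: N-bromosuccinimide (O=C1CCC(=O)N1Br)
Why: Electrophilic aromatic bromination: C5 is ortho and para to the two hydroxyls and meta to the formyl group, whereas the other free position is ortho to the formyl group and meta to both hydroxyls, so monobromination at C5 is expected.

Step 9
Reactants: 15 5-bromo-2,4-dihydroxy-3-methoxybenzaldehyde
Product: 16 5-bromo-3-methoxy-2,4-bis(methoxymethoxy)benzaldehyde
Conditions: MOMCl (3 equiv), i-Pr2NEt (4 equiv), CH2Cl2, 0 °C → reflux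
Reagents that add atoms: chloromethyl methyl ether (COCCl)
Why: Williamson-type O-alkylation of both phenols with the reactive α-chloro ether; the aldehyde and the aryl bromide are inert.

Step 10
Reactants: 16 5-bromo-3-methoxy-2,4-bis(methoxymethoxy)benzaldehyde
Product: 17 [5-bromo-3-methoxy-2,4-bis(methoxymethoxy)phenyl]methanol
Conditions: NaBH4, MeOH, 0 °C
Reagents that add atoms: none
Why: Borohydride reduction of the aryl aldehyde to the benzylic alcohol; the acetals and the aryl bromide are not reduced.

Step 11
Reactants: 17 [5-bromo-3-methoxy-2,4-bis(methoxymethoxy)phenyl]methanol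
Product: 18 1-bromo-5-(bromomethyl)-3-methoxy-2,4-bis(methoxymethoxy)benzene
Conditions: CBr4, PPh3, 2,6-lutidine (cat.), CH2Cl2, 0 °C
Reagents that add atoms: carbon tetrabromide (BrC(Br)(Br)Br)
Why: Appel bromination of the primary benzylic alcohol under buffered conditions that spare the MOM acetals; the reactive bromide is used at once.

Step 12
Reactants: 12 tert-butyl (4aS,8aR)-2,4a-dimethyl-5-methylidene-3,4,4a,5,6,7,8,8a-octahydronaphthalene-1-carboxylate; 18 1-bromo-5-(bromomethyl)-3-methoxy-2,4-bis(methoxymethoxy)benzene
Product: 20 tert-butyl (1S,2S,4aS,8aR)-1-{[5-bromo-3-methoxy-2,4-bis(methoxymethoxy)phenyl]methyl}-2,4a-dimethyl-5-methylidenedecahydronaphthalene-1-carboxylate, via lithium ester enolate 19 (not isolated)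
Conditions: Li (2.5 equiv), NH3(l)/THF, t-BuOH (1.0 equiv), −78 °C; isoprene; NH3 evaporated; 18 (1.5 equiv), THF, −78 → 0 °C
Reagents that add atoms: none
Why: Birch-type reductive alkylation of an α,β-unsaturated ester: two-electron reduction with protonation of C8 along the axial direction from the α-face should leave the C8 methyl equatorial (β), and the exocyclic ester enolate 19 is benzylated from the α-face because the axial C5 methyl blocks the β-face, so at C9 the ester ends up axial (β) and the arylmethyl group equatorial (α); the isolated 1,1-disubstituted alkene is not reduced.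

Step 13
Reactants: 20 tert-butyl (1S,2S,4aS,8aR)-1-{[5-bromo-3-methoxy-2,4-bis(methoxymethoxy)phenyl]methyl}-2,4a-dimethyl-5-methylidenedecahydronaphthalene-1-carboxylate
Product: 21 [(1S,2S,4aS,8aR)-1-{[5-bromo-3-methoxy-2,4-bis(methoxymethoxy)phenyl]methyl}-2,4a-dimethyl-5-methylidenedecahydronaphthalen-1-yl]methanol
Conditions: LiAlH4 (3 equiv), THF, 0 → 40 °C; aq. NaOH work-up
Reagents that add atoms: none
Why: Hydride reduction of the hindered neopentylic tert-butyl ester to the primary alcohol; the aryl bromide, the MOM ethers and the exocyclic alkene are inert at this temperature and no stereocentre is touched.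

Step 14
Reactants: 21 [(1S,2S,4aS,8aR)-1-{[5-bromo-3-methoxy-2,4-bis(methoxymethoxy)phenyl]methyl}-2,4a-dimethyl-5-methylidenedecahydronaphthalen-1-yl]methanol
Product: 22 methyl 5-{[(1S,2S,4aS,8aR)-1-(hydroxymethyl)-2,4a-dimethyl-5-methylidenedecahydronaphthalen-1-yl]methyl}-3-methoxy-2,4-bis(methoxymethoxy)benzoate
Conditions: Pd(OAc)2 (5 mol%), Xantphos (10 mol%), CO (1 atm), Et3N, MeOH/toluene, 70 °C
Reagents that add atoms: carbon monoxide ([C-]#[O+]); methanol (CO)
Why: Palladium-catalysed methoxycarbonylation of the aryl bromide (oxidative addition to zerovalent palladium, CO insertion, methanolysis) installs the benzoate only after the aliphatic ester has been reduced, which removes the ester/ester selectivity problem; the free primary alcohol cannot compete with methanol as solvent.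

Step 15
Reactants: 22 methyl 5-{[(1S,2S,4aS,8aR)-1-(hydroxymethyl)-2,4a-dimethyl-5-methylidenedecahydronaphthalen-1-yl]methyl}-3-methoxy-2,4-bis(methoxymethoxy)benzoate
Product: 23 methyl 2,4-dihydroxy-5-{[(1S,2S,4aS,8aR)-1-(hydroxymethyl)-2,4a-dimethyl-5-methylidenedecahydronaphthalen-1-yl]methyl}-3-methoxybenzoate
Conditions: HCl (0.5 M), MeOH, 0 °C → rt
Reagents that add atoms: none
Why: Acid-catalysed acetal exchange with methanol cleaves both aryl MOM ethers under dilute, cold conditions chosen to spare the acid-sensitive exocyclic alkene and the methyl ester; no stereocentre is touched.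

**Compound list**

1 | 3-ethoxycyclohex-2-en-1-one | CCOC1=CC(=O)CCC1 | starting material
2 | tert-butyl acetate | CC(=O)OC(C)(C)C | starting material
3 | tert-butyl 2-(3-ethoxy-1-hydroxycyclohex-2-en-1-yl)acetate (racemic) | CCOC1=CC(O)(CC(=O)OC(C)(C)C)CCC1 | intermediate
4 | tert-butyl 2-(3-oxocyclohex-1-en-1-yl)acetate | O=C1C=C(CC(=O)OC(C)(C)C)CCC1 | intermediate
5 | tert-butyl 2-[(1S)-3-(diphenylsilyloxy)cyclohex-2-en-1-yl]acetate | O([SiH](c1ccccc1)c1ccccc1)C2=C[C@H](CC(=O)OC(C)(C)C)CCC2 | intermediate
6 | tert-butyl 2-[(1S)-2-methyl-3-oxocyclohexyl]acetate (C2 epimers, trans expected as major) | O=C1CCC[C@@H](CC(=O)OC(C)(C)C)C1C | intermediate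
7 | methyl acrylate (methyl prop-2-enoate) | C=CC(=O)OC | starting material
8 | tert-butyl 2-[(1S,2S)-2-(3-methoxy-3-oxopropyl)-2-methyl-3-oxocyclohexyl]acetate | O=C1CCC[C@@H](CC(=O)OC(C)(C)C)[C@]1(C)CCC(=O)OC | intermediate
9 | tert-butyl (4aS,8aS)-4a-methyl-2,5-dioxodecahydronaphthalene-1-carboxylate (trans-fused; C1 epimers and enol form) | O=C1CCC[C@H]2C(C(=O)OC(C)(C)C)C(=O)CC[C@]12C | intermediate
10 | tert-butyl (4aS,8aS)-4a-methyl-5-methylidene-2-oxodecahydronaphthalene-1-carboxylate (C1 epimers and enol form) | C=C1CCC[C@H]2C(C(=O)OC(C)(C)C)C(=O)CC[C@]12C | intermediate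
11 | tert-butyl (4aS,8aR)-4a-methyl-5-methylidene-2-(trifluoromethylsulfonyloxy)-3,4,4a,5,6,7,8,8a-octahydronaphthalene-1-carboxylate | C=C1CCC[C@H]2C(C(=O)OC(C)(C)C)=C(OS(=O)(=O)C(F)(F)F)CC[C@]12C | intermediate
12 | tert-butyl (4aS,8aR)-2,4a-dimethyl-5-methylidene-3,4,4a,5,6,7,8,8a-octahydronaphthalene-1-carboxylate | C=C1CCC[C@H]2C(C(=O)OC(C)(C)C)=C(C)CC[C@]12C | intermediate
13 | 2-methoxybenzene-1,3-diol (2-methoxyresorcinol) | COc1c(O)cccc1O | starting material
14 | 2,4-dihydroxy-3-methoxybenzaldehyde | O=Cc1ccc(O)c(OC)c1O | intermediate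
15 | 5-bromo-2,4-dihydroxy-3-methoxybenzaldehyde | O=Cc1cc(Br)c(O)c(OC)c1O | intermediate
16 | 5-bromo-3-methoxy-2,4-bis(methoxymethoxy)benzaldehyde | O=Cc1cc(Br)c(OCOC)c(OC)c1OCOC | intermediate
17 | [5-bromo-3-methoxy-2,4-bis(methoxymethoxy)phenyl]methanol | OCc1cc(Br)c(OCOC)c(OC)c1OCOC | intermediate
18 | 1-bromo-5-(bromomethyl)-3-methoxy-2,4-bis(methoxymethoxy)benzene | BrCc1cc(Br)c(OCOC)c(OC)c1OCOC | intermediate
19 | lithium enolate of tert-butyl (2S,4aS,8aR)-2,4a-dimethyl-5-methylidenedecahydronaphthalene-1-carboxylate (C1=C(OLi)Ot-Bu) | C=C1CCC[C@H]2C(=C([O-])OC(C)(C)C)[C@@H](C)CC[C@]12C.[Li+] | intermediate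
20 | tert-butyl (1S,2S,4aS,8aR)-1-{[5-bromo-3-methoxy-2,4-bis(methoxymethoxy)phenyl]methyl}-2,4a-dimethyl-5-methylidenedecahydronaphthalene-1-carboxylate | C=C1CCC[C@H]2[C@](C(=O)OC(C)(C)C)(Cc3cc(Br)c(OCOC)c(OC)c3OCOC)[C@@H](C)CC[C@]12C | intermediate
21 | [(1S,2S,4aS,8aR)-1-{[5-bromo-3-methoxy-2,4-bis(methoxymethoxy)phenyl]methyl}-2,4a-dimethyl-5-methylidenedecahydronaphthalen-1-yl]methanol | C=C1CCC[C@H]2[C@](CO)(Cc3cc(Br)c(OCOC)c(OC)c3OCOC)[C@@H](C)CC[C@]12C | intermediate
22 | methyl 5-{[(1S,2S,4aS,8aR)-1-(hydroxymethyl)-2,4a-dimethyl-5-methylidenedecahydronaphthalen-1-yl]methyl}-3-methoxy-2,4-bis(methoxymethoxy)benzoate | C=C1CCC[C@H]2[C@](CO)(Cc3cc(C(=O)OC)c(OCOC)c(OC)c3OCOC)[C@@H](C)CC[C@]12C | intermediate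
23 | methyl 2,4-dihydroxy-5-{[(1S,2S,4aS,8aR)-1-(hydroxymethyl)-2,4a-dimethyl-5-methylidenedecahydronaphthalen-1-yl]methyl}-3-methoxybenzoate | C=C1CCC[C@H]2[C@](CO)(Cc3cc(C(=O)OC)c(O)c(OC)c3O)[C@@H](C)CC[C@]12C | target

**Step count and risks**

Total steps: 15. Longest linear sequence: 10 steps (steps 1–6 and 12–15); the arene branch (steps 7–11) joins at step 12.

Steps most likely to fail:

Step 12 (reductive benzylation). What may go wrong: the hindered enolate may be protonated in the ammonia-derived medium or the ester over-reduced before C-alkylation, and the electron-rich benzylic bromide may be consumed by residual lithium or alkoxide. The fallback sets out from 12 and returns at 20. Compound 12 is reduced with Li in NH3/THF and quenched with solid NH4Cl to isolate the saturated ester tert-butyl (2S,4aS,8aS)-2,4a-dimethyl-5-methylidenedecahydronaphthalene-1-carboxylate F1 (C1 epimers). F1 is then deprotonated in a separate operation with LiN(i-Pr)2 in THF/HMPA and the preformed enolate is alkylated with 18 to give 20. The facial argument at C9 is unchanged, but reduction and alkylation are decoupled and each can be driven to completion on its own.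

Step 3 (Michael–Dieckmann annulation). What may go wrong: Michael addition at the less substituted α-carbon or on the face syn to the side chain, and oligomerisation of the acrylate under alkoxide. The fallback sets out from 6 and returns at 9. Ketone 6 is condensed with (S)-1-phenylethylamine (toluene, reflux, water removal; the antipode is used if it proves to be the matched one) to the imine tert-butyl 2-[(1S)-2-methyl-3-{[(1S)-1-phenylethyl]imino}cyclohexyl]acetate F2. Its more substituted secondary enamine tautomer adds to 7 under neutral conditions (THF, 40 °C) in an aza-ene-type Michael addition to give the imine methyl 3-[(1S,2S)-2-(2-tert-butoxy-2-oxoethyl)-1-methyl-6-{[(1S)-1-phenylethyl]imino}cyclohexyl]propanoate F3. Hydrolysis with aqueous AcOH gives keto diester 8, now isolated, which is cyclised in a separate Dieckmann step (KOt-Bu, THF) to 9.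

Step 2 (conjugate reduction and methylation). What may go wrong: over-alkylation and proton-transfer scrambling of the fluoride-generated enolate, and erosion of enantioselectivity by base-mediated deconjugation of 4. The fallback sets out from 5 and returns at 6. Silyl enol ether 5 is isolated after the CuH reduction and cyclopropanated with Et2Zn/CH2I2 (Simmons–Smith, CH2Cl2, 0 °C) to the siloxycyclopropane tert-butyl 2-[(2S)-6-(diphenylsilyloxy)bicyclo[4.1.0]heptan-2-yl]acetate F4. F4 is opened with K2CO3 in MeOH at the CH2–C(O) bond to the α-methyl ketone 6, which fixes mono-methylation at C5.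

Further compounds
F1 | step 12 | tert-butyl (2S,4aS,8aS)-2,4a-dimethyl-5-methylidenedecahydronaphthalene-1-carboxylate (C1 epimers) | C=C1CCC[C@H]2C(C(=O)OC(C)(C)C)[C@@H](C)CC[C@]12C
F2 | step 3 | tert-butyl 2-[(1S)-2-methyl-3-{[(1S)-1-phenylethyl]imino}cyclohexyl]acetate | C[C@H](N=C1CCC[C@@H](CC(=O)OC(C)(C)C)C1C)c1ccccc1
F3 | step 3 | methyl 3-[(1S,2S)-2-(2-tert-butoxy-2-oxoethyl)-1-methyl-6-{[(1S)-1-phenylethyl]imino}cyclohexyl]propanoate | C[C@H](N=C1CCC[C@@H](CC(=O)OC(C)(C)C)[C@]1(C)CCC(=O)OC)c1ccccc1
F4 | step 2 | tert-butyl 2-[(2S)-6-(diphenylsilyloxy)bicyclo[4.1.0]heptan-2-yl]acetate | CC(C)(C)OC(=O)C[C@@H]1CCCC2(O[SiH](c3ccccc3)c3ccccc3)CC12
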